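**Overview**

Retrosynthesis: both O-benzyl groups are put back on and the lactone is opened at the C9(=O)–O bond. C9'H2OH is traced to the inner carbon of an (E)-propenyl group, and C8–C8' is cut by a retro-[3,3] shift to an allylic ester. The ester C–O, C7–C8 and C7'–alkyne bonds are the remaining cuts.
Enabling feature: in the butyrolactone ring, C8 bears O, C7H2Ar and the C9 carbonyl, so it is the α-carbon of an α-alkoxy ester enolate. It is bonded to C8', which bears H, C7'H2Ar' and the ring C9'H2–O, so C8' is an allyl terminus and the adjacent alkene carbon becomes C9'.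
Forward: a racemic α-benzyloxy acid (three steps) and an (S,Z)-allylic alcohol (two steps) are joined as an ester, and an Ireland–Claisen rearrangement links C8 to C8'. The lactone, the only ring to be made, closes once the propenyl group is cut down to C9'H2OH; both arenes are bought.
Stereochemistry: (S)-but-3-yn-2-ol is the only chiral input. Its carbinol centre, the Z-alkene and the lithium-chelated enolate geometry fix C8 and C8' together in one chair, and the carbinol carbon then leaves as acetaldehyde.

Key step: step 7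

Remark: lignan numbering is used (C7–C8–C9 for the guaiacyl half with C9 the lactone carbonyl, C7'–C8'–C9' for the veratryl half with C9' the lactone CH2O). Ar = 4-benzyloxy-3-methoxyphenyl and Ar' = 3,4-dimethoxyphenyl. Veratryl chloride is assumed to be bought and used fresh, because it does not store well.

Step 1
Reactants: 1 O-benzylvanillyl alcohol [4-(benzyloxy)-3-methoxybenzyl alcohol]
Product: 2 O-benzylvanillyl bromide [4-(benzyloxy)-3-methoxybenzyl bromide]
Conditions: PBr3 (0.4 equiv), Et2O, 0 °C; used without storage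
Reagents that add atoms: phosphorus tribromide BrP(Br)Br
Why: Bromination of an alcohol with PBr3, in which the hydroxyl is activated as a phosphite ester and displaced by bromide (SN2), is fast at this electron-rich benzylic carbon and leaves the aryl ethers alone.

Step 2
Reactants: 3 methyl 2-(benzyloxy)acetate; 2 O-benzylvanillyl bromide
Product: 5 methyl 2-(benzyloxy)-3-[4-(benzyloxy)-3-methoxyphenyl]propanoate (racemic), via lithium enolate of the glycolate 4 (not isolated)
Conditions: LDA, THF, −78 °C; then DMPU, 2, −78 → −30 °C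
Reagents that add atoms: none
Why: Ester enolate alkylation (SN2) with a very reactive benzylic bromide, with DMPU loosening the lithium aggregates so that C-alkylation outruns self-condensation; the new centre is left racemic on purpose because step 7 flattens it.

Step 3
Reactants: 5 methyl 2-(benzyloxy)-3-[4-(benzyloxy)-3-methoxyphenyl]propanoate
Product: 6 2-(benzyloxy)-3-[4-(benzyloxy)-3-methoxyphenyl]propanoic acid (racemic)
Conditions: LiOH·H2O, THF/MeOH/H2O, rt; 1 M HCl
Reagents that add atoms: lithium hydroxide [Li+].[OH-]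
Why: Ordinary saponification (BAc2) of an unhindered methyl ester, to which both benzyl ethers are inert.

Step 4
Reactants: 7 (S)-but-3-yn-2-ol; 8 veratryl chloride [3,4-dimethoxybenzyl chloride]
Product: 11 (2S)-5-(3,4-dimethoxyphenyl)pent-3-yn-2-ol, via veratryl iodide 9 (not isolated), via copper(I) acetylide 10 (not isolated)
Conditions: CuI, NaI, Cs2CO3 (1 equiv each), DMF, rt, N2
Reagents that add atoms: none
Why: Copper-mediated sp–sp3 coupling of a terminal alkyne with a benzylic halide, in which Finkelstein exchange supplies iodide 9 and carbonate/CuI supply acetylide 10; the weak base at room temperature limits the propargyl-to-allene shift, and the carbinol centre takes no part.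

Step 5
Reactants: 11 (2S)-5-(3,4-dimethoxyphenyl)pent-3-yn-2-ol
Product: 12 (2S,3Z)-5-(3,4-dimethoxyphenyl)pent-3-en-2-ol
Conditions: H2 (1 atm), Lindlar catalyst, quinoline, EtOAc, rt, stopped after one equivalent of H2
Reagents that add atoms: none
Why: Lindlar semihydrogenation delivers both hydrogens syn from the poisoned palladium surface and so gives the Z-alkene that step 7 requires, without touching the (S)-carbinol.

Step 6
Reactants: 6 2-(benzyloxy)-3-[4-(benzyloxy)-3-methoxyphenyl]propanoic acid; 12 (2S,3Z)-5-(3,4-dimethoxyphenyl)pent-3-en-2-ol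
Product: 13 (2S,3Z)-5-(3,4-dimethoxyphenyl)pent-3-en-2-yl 2-(benzyloxy)-3-[4-(benzyloxy)-3-methoxyphenyl]propanoate (both epimers at the acyl α-carbon)
Conditions: DCC, DMAP (cat.), CH2Cl2, 0 °C → rt
Reagents that add atoms: none
Why: Steglich esterification acylates the O–H bond and never breaks the carbinol C–O bond, so the (S) centre and the Z-alkene are retained, and the epimer mixture at the α-carbon is of no consequence.

Step 7
Reactants: 13 (2S,3Z)-5-(3,4-dimethoxyphenyl)pent-3-en-2-yl 2-(benzyloxy)-3-[4-(benzyloxy)-3-methoxyphenyl]propanoate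
Product: 17 (2S,3S,4E)-2-(benzyloxy)-2-[4-(benzyloxy)-3-methoxybenzyl]-3-(3,4-dimethoxybenzyl)hex-4-enoic acid, via chelated lithium enolate 14 (not isolated), via silyl ketene acetal 15 (not isolated), via trimethylsilyl ester 16 (not isolated)
Conditions: LDA, THF (no HMPA), −78 °C; TMSCl/Et3N, −78 °C → rt, then 40 °C; 1 M HCl, THF
Reagents that add atoms: none
Why: LDA removes the α-proton of either epimer of 13, and lithium bridging the enolate oxygen and the α-benzyloxy oxygen holds OLi and OBn cis in 14, so silylation gives a single (Z)-silyl ketene acetal 15, which on warming undergoes a concerted suprafacial [3,3] shift that forms C8–C8', breaks the allylic C–O bond and moves the alkene out to C9'. This is a chelation-controlled Ireland–Claisen rearrangement, whose closest known cases are O-alkyl lactate and glycolate esters of secondary allylic alcohols, and no ring closes in it. In the chair the carbinol methyl sits equatorial, because an axial methyl would meet the axial Z-CH2Ar' group in a 1,3-diaxial contact; this choice selects the face of the allyl terminus, so the (S)-carbinol fixes C8' as S and makes the new alkene E. C8 is fixed as S by the ketene acetal geometry: OBn, trans to the allylic oxygen, is equatorial, and CH2Ar is axial and anti to CH2Ar' across the new bond, which is the trans-dibenzyl arrangement of the target with O cis to the C8' benzyl. The step needs one enolate geometry, one allyl face and chair over boat, and these are secured by the α-OBn chelate, the allylic strain of the Z-alkene and the open-chain substrate respectively.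

Step 8
Reactants: 17 (2S,3S,4E)-2-(benzyloxy)-2-[4-(benzyloxy)-3-methoxybenzyl]-3-(3,4-dimethoxybenzyl)hex-4-enoic acid
Product: 19 (2S,3R)-2-(benzyloxy)-2-[4-(benzyloxy)-3-methoxybenzyl]-3-(3,4-dimethoxybenzyl)-4-oxobutanoic acid (same spatial arrangement; descriptor changes by priority only), via vicinal diol 18 (not isolated)
Conditions: OsO4 (cat.), NaIO4, 2,6-lutidine, dioxane/H2O, rt; crude product taken on at once
Reagents that add atoms: osmium tetroxide O=[Os](=O)(=O)=O; sodium periodate [Na+].[O-]I(=O)(=O)=O
Why: Lemieux–Johnson cleavage, in which osmium dihydroxylates the only alkene, periodate splits diol 18, and lutidine keeps the carboxyl as its salt and the medium too mild for enolisation at C8', while the fully etherified arenes are spared.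

Step 9
Reactants: 19 (2S,3R)-2-(benzyloxy)-2-[4-(benzyloxy)-3-methoxybenzyl]-3-(3,4-dimethoxybenzyl)-4-oxobutanoic acid
Product: 21 O,O'-dibenzyl trachelogenin [(3S,4S)-3-(benzyloxy)-3-[4-(benzyloxy)-3-methoxybenzyl]-4-(3,4-dimethoxybenzyl)oxolan-2-one], via hydroxy acid 20 (not isolated)
Conditions: NaBH4, MeOH, 0 °C; 1 M HCl; TsOH·H2O (cat.), CH2Cl2, rt
Reagents that add atoms: none
Why: Borohydride reduction of the aldehyde (in whichever ring–chain form it rests) gives the C9' primary alcohol, and acid-catalysed 5-exo-trig lactonisation onto the C9 carboxyl follows readily thanks to the fully substituted C8, with no bond to either stereocentre changed.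

Step 10
Reactants: 21 O,O'-dibenzyl trachelogenin
Product: 22 trachelogenin [(3S,4S)-4-(3,4-dimethoxybenzyl)-3-hydroxy-3-(4-hydroxy-3-methoxybenzyl)oxolan-2-one]
Conditions: H2 (1 atm), Pd(OH)2/C, EtOAc/EtOH, rt
Reagents that add atoms: none
Why: Catalytic hydrogenolysis cleaves the phenolic and the tertiary benzyl ether at their O–CH2Ph bonds, so the C8–O bond and its configuration persist, and the molecule holds no other benzylic C–O bond.

**Compound list**

1 | O-benzylvanillyl alcohol, 4-(benzyloxy)-3-methoxybenzyl alcohol | COc1cc(CO)ccc1OCc1ccccc1 | starting material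
2 | O-benzylvanillyl bromide, 4-(benzyloxy)-3-methoxybenzyl bromide | COc1cc(CBr)ccc1OCc1ccccc1 | intermediate
3 | methyl 2-(benzyloxy)acetate | COC(=O)COCc1ccccc1 | starting material
4 | lithium enolate of 3 | COC(O[Li])=COCc1ccccc1 | intermediate
5 | methyl 2-(benzyloxy)-3-[4-(benzyloxy)-3-methoxyphenyl]propanoate, racemic | COc1cc(CC(OCc2ccccc2)C(=O)OC)ccc1OCc1ccccc1 | intermediate
6 | 2-(benzyloxy)-3-[4-(benzyloxy)-3-methoxyphenyl]propanoic acid, racemic | COc1cc(CC(OCc2ccccc2)C(=O)O)ccc1OCc1ccccc1 | intermediate
7 | (S)-but-3-yn-2-ol | C[C@H](O)C#C | starting material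
8 | veratryl chloride, 3,4-dimethoxybenzyl chloride | COc1ccc(CCl)cc1OC | starting material
9 | veratryl iodide, 3,4-dimethoxybenzyl iodide | COc1ccc(CI)cc1OC | intermediate
10 | copper(I) acetylide of 7, [(3S)-3-hydroxybut-1-yn-1-yl]copper | C[C@H](O)C#C[Cu] | intermediate
11 | (2S)-5-(3,4-dimethoxyphenyl)pent-3-yn-2-ol | C[C@H](O)C#CCc1ccc(OC)c(OC)c1 | intermediate
12 | (2S,3Z)-5-(3,4-dimethoxyphenyl)pent-3-en-2-ol | C[C@H](O)/C=C\Cc1ccc(OC)c(OC)c1 | intermediate
13 | (2S,3Z)-5-(3,4-dimethoxyphenyl)pent-3-en-2-yl 2-(benzyloxy)-3-[4-(benzyloxy)-3-methoxyphenyl]propanoate, epimers at the acyl α-carbon | O=C(O[C@@H](C)/C=C\Cc1ccc(OC)c(OC)c1)C(OCc1ccccc1)Cc1ccc(OCc2ccccc2)c(OC)c1 | intermediate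
14 | chelated lithium enolate of 13, OLi cis to OBn | [Li]O/C(O[C@@H](C)/C=C\Cc1ccc(OC)c(OC)c1)=C(\OCc1ccccc1)Cc1ccc(OCc2ccccc2)c(OC)c1 | intermediate
15 | (Z)-trimethylsilyl ketene acetal of 13, OSi cis to OBn | C[Si](C)(C)O/C(O[C@@H](C)/C=C\Cc1ccc(OC)c(OC)c1)=C(\OCc1ccccc1)Cc1ccc(OCc2ccccc2)c(OC)c1 | intermediate
16 | trimethylsilyl ester of 17 | COc1cc(C[C@@](OCc2ccccc2)(C(=O)O[Si](C)(C)C)[C@H](/C=C/C)Cc2ccc(OC)c(OC)c2)ccc1OCc1ccccc1 | intermediate
17 | (2S,3S,4E)-2-(benzyloxy)-2-[4-(benzyloxy)-3-methoxybenzyl]-3-(3,4-dimethoxybenzyl)hex-4-enoic acid | COc1cc(C[C@@](OCc2ccccc2)(C(=O)O)[C@H](/C=C/C)Cc2ccc(OC)c(OC)c2)ccc1OCc1ccccc1 | intermediate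
18 | (2S,3S)-2-(benzyloxy)-2-[4-(benzyloxy)-3-methoxybenzyl]-3-(3,4-dimethoxybenzyl)-4,5-dihydroxyhexanoic acid, syn-diol, both facial isomers | COc1cc(C[C@@](OCc2ccccc2)(C(=O)O)[C@H](C(O)C(C)O)Cc2ccc(OC)c(OC)c2)ccc1OCc1ccccc1 | intermediate
19 | (2S,3R)-2-(benzyloxy)-2-[4-(benzyloxy)-3-methoxybenzyl]-3-(3,4-dimethoxybenzyl)-4-oxobutanoic acid | COc1cc(C[C@@](OCc2ccccc2)(C(=O)O)[C@H](C=O)Cc2ccc(OC)c(OC)c2)ccc1OCc1ccccc1 | intermediate
20 | (2S,3S)-2-(benzyloxy)-2-[4-(benzyloxy)-3-methoxybenzyl]-3-(3,4-dimethoxybenzyl)-4-hydroxybutanoic acid | COc1cc(C[C@@](OCc2ccccc2)(C(=O)O)[C@H](CO)Cc2ccc(OC)c(OC)c2)ccc1OCc1ccccc1 | intermediate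
21 | O,O'-dibenzyl trachelogenin, (3S,4S)-3-(benzyloxy)-3-[4-(benzyloxy)-3-methoxybenzyl]-4-(3,4-dimethoxybenzyl)oxolan-2-one | COc1cc(C[C@@]2(OCc3ccccc3)C(=O)OC[C@@H]2Cc2ccc(OC)c(OC)c2)ccc1OCc1ccccc1 | intermediate
22 | trachelogenin, (3S,4S) = (8S,8'S) | COc1cc(C[C@@]2(O)C(=O)OC[C@@H]2Cc2ccc(OC)c(OC)c2)ccc1O | target

**Step count**

Total steps: 10.
Longest linear sequence: 8 steps (1, 2, 3, 6, 7, 8, 9, 10). The allylic alcohol branch (steps 4 and 5) joins at step 6.

**Steps most likely to fail**

**Step 7.** Chelation during enolisation of the α-branched ester may be incomplete, so some of the other ketene acetal geometry forms. Part of the material may also pass through a boat, because the axial Z-substituent presses on the silyloxy group. Either process erodes the C8/C8' relationship.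

The fallback keeps the [3,3] shift for the C8–C8' bond but no longer asks it to set the quaternary centre. It sets out from 3, 12 and 2 and comes back at 21.
- Ester 3 is saponified to benzyloxyacetic acid F1, which is coupled with 12 (DCC, DMAP) to (2S,3Z)-5-(3,4-dimethoxyphenyl)pent-3-en-2-yl 2-(benzyloxy)acetate F2.
- Chelation-controlled Ireland–Claisen rearrangement of this unbranched glycolate (LDA; TMSCl) is the best-behaved case of the reaction. It should give (2S,3S,4E)-2-(benzyloxy)-3-(3,4-dimethoxybenzyl)hex-4-enoic acid F3, with C8' set by the same chair.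
- Lemieux–Johnson cleavage gives (2S,3R)-2-(benzyloxy)-3-(3,4-dimethoxybenzyl)-4-oxobutanoic acid F4.
- Borohydride reduction with acidic lactonisation gives (3S,4S)-3-(benzyloxy)-4-(3,4-dimethoxybenzyl)oxolan-2-one F5.
- Deprotonation (LiHMDS, THF, −78 °C) flattens C8, and bromide 2 then approaches from the face away from the C8' benzyl group. This is the familiar trans-selective alkylation of β-benzyl butyrolactones, and it places CH2Ar trans and OBn cis to CH2Ar', which is 21.

**Step 4.** The doubly activated propargylic-benzylic CH2 may isomerise to the allene under base. The electron-rich benzylic halide may decay by solvolysis, and the free carbinol may be O-benzylated.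

The fallback replaces the sp–sp3 coupling by an sp2–sp3 coupling on a preformed Z-alkene. It sets out from 7 and 8 and comes back at 12, so step 5 also falls away.
- Alkynol 7 is iodinated at the terminus (NIS, cat. AgNO3, acetone) to (S)-4-iodobut-3-yn-2-ol F6.
- Diimide (2-nitrobenzenesulfonyl hydrazide, Et3N) reduces this syn to (2S,3Z)-4-iodobut-3-en-2-ol F7.
- Zinc dust with LiCl inserts into chloride 8 to give 3,4-dimethoxybenzylzinc chloride F8.
- Negishi coupling of F7 with F8 (Pd(OAc)2, SPhos, THF, rt) joins the two with retention of alkene geometry. The free secondary hydroxyl is tolerated, and no skipped aryl alkyne is ever exposed to base.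

**Step 2.** Self-condensation of the glycolate enolate and decay of the labile bromide may compete with a C-alkylation that is slow at low temperature, and a second alkylation is possible.

The fallback forms the C7–C8 bond by a fast carbonyl addition instead of an SN2 reaction. It sets out from 1 and 3 and comes back at 5.
- Alcohol 1 is oxidised (MnO2, CH2Cl2) to 4-(benzyloxy)-3-methoxybenzaldehyde F9.
- Enolate 4, made from 3 with LDA, adds to F9 at −78 °C to give methyl 2-(benzyloxy)-3-[4-(benzyloxy)-3-methoxyphenyl]-3-hydroxypropanoate F10.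
- Mesylation (MsCl, Et3N) gives the 3-mesylate F11, and DBU eliminates it to methyl 2-(benzyloxy)-3-[4-(benzyloxy)-3-methoxyphenyl]prop-2-enoate F12.
- Conjugate reduction with magnesium in methanol is a known way from α-alkoxycinnamates to α-alkoxy-dihydrocinnamates. It spares benzyl ethers and gives racemic 5.

**Further compounds**

F1 | step 7 | benzyloxyacetic acid | OC(=O)COCc1ccccc1
F2 | step 7 | (2S,3Z)-5-(3,4-dimethoxyphenyl)pent-3-en-2-yl 2-(benzyloxy)acetate | O=C(COCc1ccccc1)O[C@@H](C)/C=C\Cc1ccc(OC)c(OC)c1
F3 | step 7 | (2S,3S,4E)-2-(benzyloxy)-3-(3,4-dimethoxybenzyl)hex-4-enoic acid | O=C(O)[C@@H](OCc1ccccc1)[C@H](/C=C/C)Cc1ccc(OC)c(OC)c1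
F4 | step 7 | (2S,3R)-2-(benzyloxy)-3-(3,4-dimethoxybenzyl)-4-oxobutanoic acid | O=C(O)[C@@H](OCc1ccccc1)[C@H](C=O)Cc1ccc(OC)c(OC)c1
F5 | step 7 | (3S,4S)-3-(benzyloxy)-4-(3,4-dimethoxybenzyl)oxolan-2-one | O=C1OC[C@H](Cc2ccc(OC)c(OC)c2)[C@@H]1OCc1ccccc1
F6 | step 4 | (S)-4-iodobut-3-yn-2-ol | C[C@H](O)C#CI
F7 | step 4 | (2S,3Z)-4-iodobut-3-en-2-ol | C[C@H](O)/C=C\I
F8 | step 4 | 3,4-dimethoxybenzylzinc chloride | COc1ccc(C[Zn]Cl)cc1OC
F9 | step 2 | 4-(benzyloxy)-3-methoxybenzaldehyde | COc1cc(C=O)ccc1OCc1ccccc1
F10 | step 2 | methyl 2-(benzyloxy)-3-[4-(benzyloxy)-3-methoxyphenyl]-3-hydroxypropanoate, diastereomer mixture | COc1cc(C(O)C(OCc2ccccc2)C(=O)OC)ccc1OCc1ccccc1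
F11 | step 2 | methyl 2-(benzyloxy)-3-[4-(benzyloxy)-3-methoxyphenyl]-3-(methylsulfonyloxy)propanoate | COc1cc(C(OS(C)(=O)=O)C(OCc2ccccc2)C(=O)OC)ccc1OCc1ccccc1
F12 | step 2 | methyl 2-(benzyloxy)-3-[4-(benzyloxy)-3-methoxyphenyl]prop-2-enoate | COc1cc(C=C(OCc2ccccc2)C(=O)OC)ccc1OCc1ccccc1
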